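**Plan** (C1–C15 numbering of the chain, C1 = alkyne CH; oxolane = O/C6/C7/C8/C9, oxepane = O/C7–C12)
- Retrosynthesis cuts, in order: C12–O and C13–Br (bromoetherification of an E-alkene); C3=C4 (Peterson); C10–Br and C9=C10 (alkylidenation of a γ-lactone); the ring O–C6 bond of the oxolane (oxygen insertion); C6–C9 and C7–C8 (ketene [2+2]).
- Enabling feature: the oxolane edge O–C6H(alkyl)–C7H(O)–C8H2–C9 is the cyclobutanone C6–C7–C8–C9 from a ketene and a Z-enol ether, plus one oxygen between the carbonyl carbon C9 and the more substituted C6, which is where a Baeyer–Villiger shift places it.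
- Forward order of rings: cyclobutanone, then five-membered lactone (the oxolane), then the C10–C15 chain at the lactone carbonyl, then the oxepane closed last between the C7 oxygen and C12; the enyne is added at the end.
- Stereochemistry: C6/C7 from an auxiliary-controlled [2+2] on a Z-enol ether, carried through the ring expansion with retention; C9/C10 from face-selective epoxidation and syn hydride delivery on a Z-alkylidene, then SN2 inversion; C12/C13 from anti addition to the E-alkene; the Z-enyne from a Z-selective Peterson olefination.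

Key step: step 6

Assumption: the ketene is taken to add anti to the aryl group of the (R)-1-arylethyl Z-enol ether in its s-trans, C–H-eclipsed conformer (the accepted model for this auxiliary); if the other face is preferred, the (S)-alcohol is used instead and nothing else changes.

Step 1
Reactants: 1 (R)-1-(2,4,6-triisopropylphenyl)ethanol; 2 trichloroethylene
Product: 4 (E)-1,2-dichlorovinyl (R)-1-(2,4,6-triisopropylphenyl)ethyl ether, via dichloroacetylene 3 (not isolated)
Conditions: KH, THF, 0 °C; then 2, −50 → 20 °C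
Reagents that add atoms: none
Why: Base-induced loss of HCl from 2 gives dichloroacetylene 3, to which the potassium alkoxide adds anti to give the E-dichlorovinyl ether (alkoxide addition to a haloalkyne), the carbinol stereocentre being untouched.

Step 2
Reactants: 4 (E)-1,2-dichlorovinyl (R)-1-(2,4,6-triisopropylphenyl)ethyl ether; 5 tert-butyl(2-iodoethoxy)dimethylsilane
Product: 7 4-(tert-butyldimethylsilyloxy)but-1-ynyl (R)-1-(2,4,6-triisopropylphenyl)ethyl ether, via lithium alkoxyacetylide 6 (not isolated)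
Conditions: n-BuLi (2.3 equiv), THF, −78 → −40 °C; then 5, HMPA, −78 → 20 °C
Reagents that add atoms: none
Why: Elimination and Cl–Li exchange convert 4 into the lithium alkoxyacetylide 6, which is alkylated by the primary iodide (SN2 alkylation of an acetylide).

Step 3
Reactants: 7 4-(tert-butyldimethylsilyloxy)but-1-ynyl (R)-1-(2,4,6-triisopropylphenyl)ethyl ether
Product: 8 (Z)-4-(tert-butyldimethylsilyloxy)but-1-enyl (R)-1-(2,4,6-triisopropylphenyl)ethyl ether
Conditions: H2 (1 atm), Pd/BaSO4, pyridine, 20 °C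
Reagents that add atoms: none
Why: Syn semihydrogenation on poisoned palladium gives the Z-enol ether, whose geometry becomes the cis C6/C7 relationship.

Step 4
Reactants: 8 (Z)-4-(tert-butyldimethylsilyloxy)but-1-enyl (R)-1-(2,4,6-triisopropylphenyl)ethyl ether; 9 trichloroacetyl chloride
Product: 11 (3R,4S)-2,2-dichloro-4-[2-(tert-butyldimethylsilyloxy)ethyl]-3-[(R)-1-(2,4,6-triisopropylphenyl)ethoxy]cyclobutan-1-one, via dichloroketene 10 (not isolated)
Conditions: Zn–Cu, Et2O, 20 °C, slow addition of 9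
Reagents that add atoms: none
Why: Ketene–enol ether [2+2] cycloaddition in which the carbonyl carbon of dichloroketene 10 bonds to the β-carbon of the enol ether, the Z geometry is kept as cis, and the ketene adds to the face anti to the aryl group of the auxiliary, setting both ring stereocentres.

Step 5
Reactants: 11 (3R,4S)-2,2-dichloro-4-[2-(tert-butyldimethylsilyloxy)ethyl]-3-[(R)-1-(2,4,6-triisopropylphenyl)ethoxy]cyclobutan-1-one
Product: 12 (2S,3S)-2-[2-(tert-butyldimethylsilyloxy)ethyl]-3-[(R)-1-(2,4,6-triisopropylphenyl)ethoxy]cyclobutan-1-one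
Conditions: Zn–Cu, NH4Cl-saturated MeOH, 20 °C
Reagents that add atoms: none
Why: Zinc reduction of the α,α-dichloroketone under buffered protic conditions removes both chlorines without β-elimination of the alkoxy group and without touching the stereocentres.

Step 6
Reactants: 12 (2S,3S)-2-[2-(tert-butyldimethylsilyloxy)ethyl]-3-[(R)-1-(2,4,6-triisopropylphenyl)ethoxy]cyclobutan-1-one
Product: 14 (4S,5S)-5-[2-(tert-butyldimethylsilyloxy)ethyl]-4-[(R)-1-(2,4,6-triisopropylphenyl)ethoxy]oxolan-2-one, via Criegee peroxyhemiketal 13 (not isolated)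
Conditions: mCPBA, NaHCO3, CH2Cl2, 0 °C
Reagents that add atoms: meta-chloroperbenzoic acid, OOC(=O)c1cccc(Cl)c1
Why: Baeyer–Villiger oxidation: the peracid adds to the strained carbonyl to give 13, and the more substituted α-carbon (the one bearing the silyloxyethyl chain) shifts from carbon to oxygen anti to the departing carboxylate, so the four-membered carbocycle becomes the five-membered oxolan-2-one by insertion of one oxygen atom. The closest precedent is the Baeyer–Villiger ring expansion of 2-alkyl- and 3-alkoxycyclobutanones made from dichloroketene–enol ether adducts. No ring is closed by cyclisation, since the oxolane arises by a 1,2-shift inside the existing ring, so no closure mode applies. No new stereocentre is formed; the migrating carbon keeps its configuration, so the cis relationship and absolute configuration from step 4 become C6 and C7 of the target. The step needs regioselectivity (secondary carbon against CH2), secured by the higher migratory aptitude of the substituted carbon, and chemoselectivity, secured by the strain-activated ketone reacting at 0 °C under bicarbonate buffer while the silyl ether, the benzylic ether and the arene stay inert.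

Step 7
Reactants: 15 (E)-1-bromopent-2-ene; 16 dibromomethane
Product: 18 (E)-1,1-dibromohex-3-ene, via dibromomethyllithium 17 (not isolated)
Conditions: LDA, THF, −90 °C; then 15, −90 → −20 °C
Reagents that add atoms: none
Why: Deprotonation of 16 gives 17, which is alkylated at the primary allylic carbon of 15 (SN2) to give the gem-dibromide with the E-alkene intact.

Step 8
Reactants: 14 (4S,5S)-5-[2-(tert-butyldimethylsilyloxy)ethyl]-4-[(R)-1-(2,4,6-triisopropylphenyl)ethoxy]oxolan-2-one; 18 (E)-1,1-dibromohex-3-ene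
Product: 19 (2S,3S,5Z)-2-[2-(tert-butyldimethylsilyloxy)ethyl]-5-[(E)-hex-3-enylidene]-3-[(R)-1-(2,4,6-triisopropylphenyl)ethoxy]oxolane
Conditions: Zn, TiCl4, TMEDA, PbCl2 (cat.), THF, 25 °C
Reagents that add atoms: none
Why: Takai–Utimoto alkylidenation of the lactone carbonyl with the reagent generated from 18, Zn and TiCl4–TMEDA, which is known to favour the Z-enol ether (ring oxygen and new chain cis).

Step 9
Reactants: 19 (2S,3S,5Z)-2-[2-(tert-butyldimethylsilyloxy)ethyl]-5-[(E)-hex-3-enylidene]-3-[(R)-1-(2,4,6-triisopropylphenyl)ethoxy]oxolane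
Product: 21 (1R,E)-1-{(2S,4S,5S)-5-[2-(tert-butyldimethylsilyloxy)ethyl]-4-[(R)-1-(2,4,6-triisopropylphenyl)ethoxy]oxolan-2-yl}hex-3-en-1-ol, via spiro-epoxide 20 (not isolated)
Conditions: DMDO, acetone–CH2Cl2, −78 °C; then DIBAL-H, −78 → −40 °C; Rochelle salt
Reagents that add atoms: dimethyldioxirane, CC1(C)OO1
Why: The electron-rich enol ether is epoxidised in preference to the E-alkene from the face opposite the two cis ring substituents, and DIBAL-H opens epoxide 20 at the acetal carbon with hydride delivered syn to the departing oxygen (known epoxidation/reductive opening of enol ethers), so H and OH add cis across the Z double bond and set C9 (S) and C10 (R).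

Step 10
Reactants: 21 (1R,E)-1-{(2S,4S,5S)-5-[2-(tert-butyldimethylsilyloxy)ethyl]-4-[(R)-1-(2,4,6-triisopropylphenyl)ethoxy]oxolan-2-yl}hex-3-en-1-ol
Product: 23 (2S,3S,5S)-5-[(1S,E)-1-bromohex-3-enyl]-2-[2-(tert-butyldimethylsilyloxy)ethyl]-3-[(R)-1-(2,4,6-triisopropylphenyl)ethoxy]oxolane, via alkoxyphosphonium bromide 22 (not isolated)
Conditions: CBr4, (n-Oct)3P, pyridine, toluene, 70 °C
Reagents that add atoms: carbon tetrabromide, BrC(Br)(Br)Br
Why: Appel-type bromination in which bromide displaces the oxyphosphonium group of 22 by SN2 and inverts C10 to (S), under the conditions customary for carbinols next to ring ethers in this family.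

Step 11
Reactants: 23 (2S,3S,5S)-5-[(1S,E)-1-bromohex-3-enyl]-2-[2-(tert-butyldimethylsilyloxy)ethyl]-3-[(R)-1-(2,4,6-triisopropylphenyl)ethoxy]oxolane
Product: 24 (2S,3S,5S)-5-[(1S,E)-1-bromohex-3-enyl]-2-(2-hydroxyethyl)oxolan-3-ol
Conditions: TFA, CH2Cl2–H2O, 0 → 20 °C
Reagents that add atoms: none
Why: Acidolysis cleaves the hindered benzylic ether at the auxiliary carbon (SN1) and hydrolyses the primary silyl ether, leaving the C–O bonds at C7 and C4 intact.

Step 12
Reactants: 24 (2S,3S,5S)-5-[(1S,E)-1-bromohex-3-enyl]-2-(2-hydroxyethyl)oxolan-3-ol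
Product: 26 2-{(1S,3R,5S,6S,8S)-5-bromo-3-[(S)-1-bromopropyl]-2,7-dioxabicyclo[4.2.1]nonan-8-yl}ethanol, via bromonium ion 25 (not isolated)
Conditions: NBS, 4 Å MS, CH2Cl2, −20 → 0 °C, dark
Reagents that add atoms: N-bromosuccinimide, O=C1CCC(=O)N1Br
Why: Bromoetherification in which the C7 hydroxyl, held cis to the C9 side chain, opens the reversibly formed bromonium ion 25 anti at C12 in a 7-exo closure, the E geometry giving the erythro (12R,13S) O/Br pair and a chair-like transition state placing the bromopropyl carbon pseudo-equatorial, cis to the C6–O bridge.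

Step 13
Reactants: 26 2-{(1S,3R,5S,6S,8S)-5-bromo-3-[(S)-1-bromopropyl]-2,7-dioxabicyclo[4.2.1]nonan-8-yl}ethanol
Product: 27 2-{(1S,3R,5S,6S,8S)-5-bromo-3-[(S)-1-bromopropyl]-2,7-dioxabicyclo[4.2.1]nonan-8-yl}acetaldehyde
Conditions: Dess–Martin periodinane, NaHCO3, CH2Cl2, 0 → 20 °C
Reagents that add atoms: none
Why: Dess–Martin oxidation of the only hydroxyl to the aldehyde under buffered conditions that do not epimerise or eliminate the β-alkoxy aldehyde.

Step 14
Reactants: 27 2-{(1S,3R,5S,6S,8S)-5-bromo-3-[(S)-1-bromopropyl]-2,7-dioxabicyclo[4.2.1]nonan-8-yl}acetaldehyde; 28 1,3-bis(triisopropylsilyl)propyne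
Product: 31 (1S,3R,5S,6S,8S)-5-bromo-3-[(S)-1-bromopropyl]-8-[(Z)-5-(triisopropylsilyl)pent-2-en-4-ynyl]-2,7-dioxabicyclo[4.2.1]nonane, via lithiated bis-silylpropyne 29 (not isolated), via β-silyl alkoxide adduct 30 (not isolated)
Conditions: 28, n-BuLi, THF, −78 °C; then 27, −78 → −20 °C
Reagents that add atoms: none
Why: Z-selective Peterson olefination (Corey–Rücker/Yamamoto protocol) in which 29 adds to the aldehyde and adduct 30 loses silanolate by syn elimination to give the Z-enyne.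

Step 15
Reactants: 31 (1S,3R,5S,6S,8S)-5-bromo-3-[(S)-1-bromopropyl]-8-[(Z)-5-(triisopropylsilyl)pent-2-en-4-ynyl]-2,7-dioxabicyclo[4.2.1]nonane
Product: 32 (1S,3R,5S,6S,8S)-5-bromo-3-[(S)-1-bromopropyl]-8-[(Z)-pent-2-en-4-ynyl]-2,7-dioxabicyclo[4.2.1]nonane
Conditions: TBAF, THF, 0 °C
Reagents that add atoms: none
Why: Fluoride cleaves the alkynyl C–Si bond to release the terminal alkyne, a desilylation the secondary bromides should tolerate at 0 °C.

**Compound list**
1 | (R)-1-(2,4,6-triisopropylphenyl)ethanol | C[C@@H](O)c1c(C(C)C)cc(C(C)C)cc1C(C)C | starting material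
2 | trichloroethylene | ClC=C(Cl)Cl | starting material
3 | dichloroacetylene (formed in situ) | ClC#CCl | intermediate
4 | (E)-1,2-dichlorovinyl (R)-1-(2,4,6-triisopropylphenyl)ethyl ether | Cl/C=C(/Cl)O[C@H](C)c1c(C(C)C)cc(C(C)C)cc1C(C)C | intermediate
5 | tert-butyl(2-iodoethoxy)dimethylsilane | CC(C)(C)[Si](C)(C)OCCI | starting material
6 | lithium alkoxyacetylide of the auxiliary (formed in situ) | [Li]C#CO[C@H](C)c1c(C(C)C)cc(C(C)C)cc1C(C)C | intermediate
7 | 4-(tert-butyldimethylsilyloxy)but-1-ynyl (R)-1-(2,4,6-triisopropylphenyl)ethyl ether | CC(C)(C)[Si](C)(C)OCCC#CO[C@H](C)c1c(C(C)C)cc(C(C)C)cc1C(C)C | intermediate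
8 | (Z)-4-(tert-butyldimethylsilyloxy)but-1-enyl (R)-1-(2,4,6-triisopropylphenyl)ethyl ether | CC(C)(C)[Si](C)(C)OCC/C=C\O[C@H](C)c1c(C(C)C)cc(C(C)C)cc1C(C)C | intermediate
9 | trichloroacetyl chloride | ClC(Cl)(Cl)C(Cl)=O | starting material
10 | dichloroketene (formed in situ) | ClC(Cl)=C=O | intermediate
11 | (3R,4S)-2,2-dichloro-4-[2-(tert-butyldimethylsilyloxy)ethyl]-3-[(R)-1-(2,4,6-triisopropylphenyl)ethoxy]cyclobutan-1-one | CC(C)(C)[Si](C)(C)OCC[C@@H]1C(=O)C(Cl)(Cl)[C@@H]1O[C@H](C)c2c(C(C)C)cc(C(C)C)cc2C(C)C | intermediate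
12 | (2S,3S)-2-[2-(tert-butyldimethylsilyloxy)ethyl]-3-[(R)-1-(2,4,6-triisopropylphenyl)ethoxy]cyclobutan-1-one | CC(C)(C)[Si](C)(C)OCC[C@@H]1C(=O)C[C@@H]1O[C@H](C)c2c(C(C)C)cc(C(C)C)cc2C(C)C | intermediate
13 | Criegee peroxyhemiketal of 12 with mCPBA (formed in situ; new carbinol centre undefined) | CC(C)(C)[Si](C)(C)OCC[C@@H]1C(O)(OOC(=O)c3cccc(Cl)c3)C[C@@H]1O[C@H](C)c2c(C(C)C)cc(C(C)C)cc2C(C)C | intermediate
14 | (4S,5S)-5-[2-(tert-butyldimethylsilyloxy)ethyl]-4-[(R)-1-(2,4,6-triisopropylphenyl)ethoxy]oxolan-2-one | CC(C)(C)[Si](C)(C)OCC[C@@H]1OC(=O)C[C@@H]1O[C@H](C)c2c(C(C)C)cc(C(C)C)cc2C(C)C | intermediate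
15 | (E)-1-bromopent-2-ene | CC/C=C/CBr | starting material
16 | dibromomethane | BrCBr | starting material
17 | dibromomethyllithium (formed in situ) | [Li]C(Br)Br | intermediate
18 | (E)-1,1-dibromohex-3-ene | CC/C=C/CC(Br)Br | intermediate
19 | (2S,3S,5Z)-2-[2-(tert-butyldimethylsilyloxy)ethyl]-5-[(E)-hex-3-enylidene]-3-[(R)-1-(2,4,6-triisopropylphenyl)ethoxy]oxolane | CC(C)(C)[Si](C)(C)OCC[C@@H]1O/C(=C\C/C=C/CC)C[C@@H]1O[C@H](C)c2c(C(C)C)cc(C(C)C)cc2C(C)C | intermediate
20 | spiro-epoxide of 19 at the exocyclic C=C, oxygen on the face opposite the ring substituents (formed in situ) | CC(C)(C)[Si](C)(C)OCC[C@@H]1O[C@@]3(O[C@@H]3C/C=C/CC)C[C@@H]1O[C@H](C)c2c(C(C)C)cc(C(C)C)cc2C(C)C | intermediate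
21 | (1R,E)-1-{(2S,4S,5S)-5-[2-(tert-butyldimethylsilyloxy)ethyl]-4-[(R)-1-(2,4,6-triisopropylphenyl)ethoxy]oxolan-2-yl}hex-3-en-1-ol | CC(C)(C)[Si](C)(C)OCC[C@@H]1O[C@H]([C@H](O)C/C=C/CC)C[C@@H]1O[C@H](C)c2c(C(C)C)cc(C(C)C)cc2C(C)C | intermediate
22 | O-(tri-n-octylphosphonio) derivative of 21, bromide salt (formed in situ) | CC(C)(C)[Si](C)(C)OCC[C@@H]1O[C@H]([C@H](O[P+](CCCCCCCC)(CCCCCCCC)CCCCCCCC)C/C=C/CC)C[C@@H]1O[C@H](C)c2c(C(C)C)cc(C(C)C)cc2C(C)C.[Br-] | intermediate
23 | (2S,3S,5S)-5-[(1S,E)-1-bromohex-3-enyl]-2-[2-(tert-butyldimethylsilyloxy)ethyl]-3-[(R)-1-(2,4,6-triisopropylphenyl)ethoxy]oxolane | CC(C)(C)[Si](C)(C)OCC[C@@H]1O[C@H]([C@@H](Br)C/C=C/CC)C[C@@H]1O[C@H](C)c2c(C(C)C)cc(C(C)C)cc2C(C)C | intermediate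
24 | (2S,3S,5S)-5-[(1S,E)-1-bromohex-3-enyl]-2-(2-hydroxyethyl)oxolan-3-ol | OCC[C@@H]1O[C@H]([C@@H](Br)C/C=C/CC)C[C@@H]1O | intermediate
25 | bromonium ion of 24 on the alkene face leading to 26 (formed in situ) | OCC[C@@H]1O[C@H]([C@@H](Br)C[C@@H]2[Br+][C@H]2CC)C[C@@H]1O | intermediate
26 | 2-{(1S,3R,5S,6S,8S)-5-bromo-3-[(S)-1-bromopropyl]-2,7-dioxabicyclo[4.2.1]nonan-8-yl}ethanol | OCC[C@@H]1O[C@H]2C[C@@H]1O[C@@H]([C@@H](Br)CC)C[C@@H]2Br | intermediate
27 | 2-{(1S,3R,5S,6S,8S)-5-bromo-3-[(S)-1-bromopropyl]-2,7-dioxabicyclo[4.2.1]nonan-8-yl}acetaldehyde | O=CC[C@@H]1O[C@H]2C[C@@H]1O[C@@H]([C@@H](Br)CC)C[C@@H]2Br | intermediate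
28 | 1,3-bis(triisopropylsilyl)propyne | CC(C)[Si](C(C)C)(C(C)C)CC#C[Si](C(C)C)(C(C)C)C(C)C | starting material
29 | 3-lithio-1,3-bis(triisopropylsilyl)propyne (formed in situ) | [Li]C(C#C[Si](C(C)C)(C(C)C)C(C)C)[Si](C(C)C)(C(C)C)C(C)C | intermediate
30 | lithium β-silyl alkoxide from 27 and 29 (formed in situ; two new centres undefined) | [Li]OC(C[C@@H]1O[C@H]2C[C@@H]1O[C@@H]([C@@H](Br)CC)C[C@@H]2Br)C(C#C[Si](C(C)C)(C(C)C)C(C)C)[Si](C(C)C)(C(C)C)C(C)C | intermediate
31 | (1S,3R,5S,6S,8S)-5-bromo-3-[(S)-1-bromopropyl]-8-[(Z)-5-(triisopropylsilyl)pent-2-en-4-ynyl]-2,7-dioxabicyclo[4.2.1]nonane | CC(C)[Si](C(C)C)(C(C)C)C#C/C=C\C[C@@H]1O[C@H]2C[C@@H]1O[C@@H]([C@@H](Br)CC)C[C@@H]2Br | intermediate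
32 | (1S,3R,5S,6S,8S)-5-bromo-3-[(S)-1-bromopropyl]-8-[(Z)-pent-2-en-4-ynyl]-2,7-dioxabicyclo[4.2.1]nonane | C#C/C=C\C[C@@H]1O[C@H]2C[C@@H]1O[C@@H]([C@@H](Br)CC)C[C@@H]2Br | target

**Totals**
Total steps: 15. Longest linear sequence: 14 (steps 1–6 and 8–15; step 7 is a one-step side branch).

**Steps most likely to fail**

1. Step 12 (bromoetherification). The oxolane ring oxygen may capture the bromonium ion faster than the hydroxyl (five-membered oxonium), and the two alkene faces may be poorly differentiated, so material may be diverted or the other anti adduct may form. The fallback sets out from 24 and comes back at 31. The alkene of 24 is epoxidised under reagent control (Shi epoxidation with the L-fructose-derived ketone, Oxone, buffered MeCN–dimethoxymethane–water) to the (12S,13S)-epoxy diol F1. CSA in CH2Cl2 lets the C7 hydroxyl open the epoxide at C12 (7-exo, inversion) to the bicyclic diol F2 with a (13S)-hydroxyl. TEMPO/PhI(OAc)2 oxidises only the primary alcohol to the hydroxy aldehyde F3. The Peterson olefination of step 14, with one extra equivalent of the lithiated propyne, gives the silyl enyne alcohol F4. Dess–Martin oxidation gives the ethyl ketone F5, L-Selectride reduction under Felkin control gives the (13R)-alcohol F6, and CBr4/(n-Oct)3P inverts it to 31.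

2. Step 8 (alkylidenation of the lactone). The carbonyl may be converted incompletely, or the gem-dibromide may be reduced before it is transferred. The fallback sets out from 14 and comes back at 19 by a modified Julia olefination of the lactone. Commercial (E)-hex-3-en-1-ol is converted by Mitsunobu reaction with 2-mercaptobenzothiazole into the sulfide F7 and oxidised (H2O2, ammonium molybdate) to the sulfone F8. F8 is added to 14 with LiHMDS in THF at −78 °C to give the hemiketal sulfone F9. DBU then triggers Smiles rearrangement and elimination to 19, the Z isomer being separated.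

3. Step 9 (epoxidation and reductive opening). Stereocontrol at C10 may erode, through residual E-enol ether, so that 21 is obtained with low diastereomeric purity at C10. The fallback sets out from such crude 21 and comes back at pure 21. Dess–Martin oxidation gives the α-alkoxy ketone F10; chelation-controlled reduction with Zn(BH4)2 (Et2O, −30 °C), zinc bridging the ring oxygen and the carbonyl, then delivers hydride to give the (10R)-alcohol 21.

Further compounds
F1 | step 12 | (2S,3S,5S)-5-{(1S)-1-bromo-2-[(2S,3S)-3-ethyloxiran-2-yl]ethyl}-2-(2-hydroxyethyl)oxolan-3-ol | OCC[C@@H]1O[C@H]([C@@H](Br)C[C@@H]2O[C@H]2CC)C[C@@H]1O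
F2 | step 12 | (S)-1-[(1S,3R,5S,6S,8S)-5-bromo-8-(2-hydroxyethyl)-2,7-dioxabicyclo[4.2.1]nonan-3-yl]propan-1-ol | OCC[C@@H]1O[C@H]2C[C@@H]1O[C@@H]([C@@H](O)CC)C[C@@H]2Br
F3 | step 12 | 2-{(1S,3R,5S,6S,8S)-5-bromo-3-[(S)-1-hydroxypropyl]-2,7-dioxabicyclo[4.2.1]nonan-8-yl}acetaldehyde | O=CC[C@@H]1O[C@H]2C[C@@H]1O[C@@H]([C@@H](O)CC)C[C@@H]2Br
F4 | step 12 | (S)-1-{(1S,3R,5S,6S,8S)-5-bromo-8-[(Z)-5-(triisopropylsilyl)pent-2-en-4-ynyl]-2,7-dioxabicyclo[4.2.1]nonan-3-yl}propan-1-ol | CC(C)[Si](C(C)C)(C(C)C)C#C/C=C\C[C@@H]1O[C@H]2C[C@@H]1O[C@@H]([C@@H](O)CC)C[C@@H]2Br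
F5 | step 12 | 1-{(1S,3R,5S,6S,8S)-5-bromo-8-[(Z)-5-(triisopropylsilyl)pent-2-en-4-ynyl]-2,7-dioxabicyclo[4.2.1]nonan-3-yl}propan-1-one | CC(C)[Si](C(C)C)(C(C)C)C#C/C=C\C[C@@H]1O[C@H]2C[C@@H]1O[C@@H](C(=O)CC)C[C@@H]2Br
F6 | step 12 | (R)-1-{(1S,3R,5S,6S,8S)-5-bromo-8-[(Z)-5-(triisopropylsilyl)pent-2-en-4-ynyl]-2,7-dioxabicyclo[4.2.1]nonan-3-yl}propan-1-ol | CC(C)[Si](C(C)C)(C(C)C)C#C/C=C\C[C@@H]1O[C@H]2C[C@@H]1O[C@@H]([C@H](O)CC)C[C@@H]2Br
F7 | step 8 | 2-[(E)-hex-3-enylsulfanyl]-1,3-benzothiazole | CC/C=C/CCSc1nc2ccccc2s1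
F8 | step 8 | 2-[(E)-hex-3-enylsulfonyl]-1,3-benzothiazole | CC/C=C/CCS(=O)(=O)c1nc2ccccc2s1
F9 | step 8 | hemiketal adduct of 14 with F8 (2-hydroxy-2-[1-(benzothiazol-2-ylsulfonyl)hex-3-enyl]oxolane; new centres undefined) | CC(C)(C)[Si](C)(C)OCC[C@@H]1OC(O)(C(C/C=C/CC)S(=O)(=O)c3nc4ccccc4s3)C[C@@H]1O[C@H](C)c2c(C(C)C)cc(C(C)C)cc2C(C)C
F10 | step 9 | (E)-1-{(2S,4S,5S)-5-[2-(tert-butyldimethylsilyloxy)ethyl]-4-[(R)-1-(2,4,6-triisopropylphenyl)ethoxy]oxolan-2-yl}hex-3-en-1-one | CC(C)(C)[Si](C)(C)OCC[C@@H]1O[C@H](C(=O)C/C=C/CC)C[C@@H]1O[C@H](C)c2c(C(C)C)cc(C(C)C)cc2C(C)C
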